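## Structural features

The target (19) is a depside: two benzene rings joined through one aryl ester, with the carboxyl carbon on C1 of ring A bonded to the oxygen on C4 of ring B. Ring A is a 3-chloro-2-hydroxy-4-methoxy-6-pentylbenzoyl unit. Ring B is olivetolic acid (2,4-dihydroxy-6-pentylbenzoic acid) acylated at O-4, so each ring carries a carbonyl flanked by a chelated phenol and a pentyl chain. There is no stereocentre and no alkene geometry, so no stereocentres stand next to each other and nothing stereochemical has to be set or preserved. The fragile groups are the aryl ester (open to hydroxide, alkoxide and amine nucleophiles), the free β-resorcylic acid of ring B (decarboxylates on heating or in acid), the aryl C–Cl bond (at risk under reducing conditions) and the free phenols. The difficulty is regiochemical, not skeletal. The chlorine must sit on C3 of ring A between hydroxyl and methoxyl, where electrophilic substitution of a preformed resorcylate is not reliably directed. In addition, O-2 and O-4 of ring A must be differentiated, and only O-4 of ring B may be acylated while its carboxyl is kept out of the way. The key step uses the fact that C1 (carboxyl), C2 and C4 (oxygens) and C6 (pentyl) of ring B are the alternating carbons of 3,5,7-trioxododecanoic acid. A 4-pyranone holds the C3, C5 and C7 carbonyls of that chain in masked form, and hydroxide releases them so that chain C2 closes onto C7 and makes the C1–C6 bond of ring B.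

## Logic of the disconnections

**19 ⇒ 18.** The O–CH2 bond of a benzyl ester on the ring B carboxyl is cut. A free ring B carboxyl would compete as an acyl donor when the rings are joined, and it makes the ring prone to lose carbon dioxide. The skeleton is unchanged, but the junction step becomes chemoselective. The forward step must remove one benzyl group without reducing the C–Cl bond or touching the aryl ester.

**18 ⇒ 16 + 10.** The acyl C–O bond of the depside is cut, the only bond between the rings. It divides the molecule into two monocyclic halves of nearly equal size. The forward step must acylate O-4 of 10 and leave the chelated O-2 alone. It must also activate the di-ortho-substituted acid 16 without masking its own hydroxyl, which is done through the anhydride 17 formed in the flask.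

**10 ⇒ 9.** The ester O–benzyl bond is cut. The forward step must alkylate the carboxylate and not a phenol, and it must run without heat.

**9 ⇒ 6 (through 8 and 7).** The C1–C6 bond of ring B is cut, and with it the aromaticity. The 1,3-relationship of the carboxyl, the two oxygens and the pentyl-bearing carbon is that of a polyketide chain, so the cut gives the open chain 7. That chain is too labile to store and is therefore held as 6, in which the ring oxygen ties chain C3 to chain C7. The arene and all its regiochemistry are reduced to the connectivity of a linear chain. The forward step must open and reclose in one pot, choose the right aldol mode and keep the carboxyl.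

**6 ⇒ 4 (through 5).** The bond between the side-chain methylene and the carboxyl carbon is cut, leaving a lateral carbanion and a one-carbon electrophile. The forward step must deprotonate the methyl group and not the first methylene of the pentyl chain, and the product must be handled cold.

**4 ⇒ 1 + 2.** The bond between the first and second carbons of the pentyl chain is cut. This returns a symmetrical commodity pyranone and a four-carbon electrophile. The forward step (through 3) must stop at mono-alkylation.

**16 ⇒ 15.** The oxidation level at the carboxyl carbon is lowered. The aldehyde is what arene formylation delivers, and its carbonyl is what steers the ether cleavage one step earlier. The forward oxidation must spare an electron-rich phenolic ring.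

**15 ⇒ 14.** The O–CH3 bond at O-2 is cut. Carrying both oxygens as methyl ethers keeps the earlier intermediates symmetrical, and the ether to be kept (O-4) is the one that cannot chelate. The forward step must cleave only the ether next to the carbonyl.

**14 ⇒ 13.** The aryl–CHO bond is cut. Since 13 is symmetrical about the axis through the chlorine-bearing and pentyl-bearing carbons, its two open positions are equivalent and no regiochemical question arises. The forward step must bring an electrophile into a position flanked by methoxyl and pentyl.

**13 ⇒ 11 (through 12).** The C–Cl bond is cut. Chlorine between the two oxygens is the hardest regiochemical element of ring A, and placing it first, at the C–H flanked by both ethers, settles it by directed metalation. Ring A is reduced to a commercial symmetrical arene. The forward step needs ring metalation and not benzylic metalation.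

## Other disconnections considered

**Alternative 1:** Ring B benzannulation on a ring A enol-ester diene.
- **Cut:** the C1–C2 and C5–C6 bonds of ring B. The four-carbon piece is the diene A1, which already carries ring A as an enol ester on the future C4 oxygen. The two-carbon piece is the ynoate A2.
- **Forward key step:** a thermal Diels–Alder addition of A1 to A2, then aromatisation by 1,2-elimination of the methoxy group and loss of silicon, to give A3.
- **In favour:** the depside ester exists before ring B does, so no O-4 versus O-2 selection on a resorcinol is needed. The carboxyl arrives already as its benzyl ester, and no decarboxylation-prone free resorcylic acid is handled. On these two points the alternative is better than the chosen plan. Regiochemistry follows from polarity matching of the nucleophilic CH2 terminus of A1 with the β-carbon of A2.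
- **Against:** A1 must be made by γ-deprotonation of a 3-aroyloxy crotonate with an amide base, where O-to-C acyl transfer and attack on the aryl ester can compete. The acyloxy group is a weak donor, and A2 is an internal β-alkyl alkynoate and so a poor dienophile; the heat it needs may cause acyl migration in A1. Ring A must still be supplied fully protected as the acyl chloride F7, which is longer to make than 16.
- **Comparison:** both plans build ring B from scratch. The chosen closure is an intramolecular aldol of one preorganised substrate; this one is a bimolecular cycloaddition of two hindered partners. The step count is estimated to be one or two steps longer. The final hydrogenolysis would remove two benzyl groups in place of one, which means longer exposure of the C–Cl bond.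

**Alternative 2:** Biomimetic diketo-dioxinone folding to protected ring A.
- **Cut:** the C1–C6 bond of ring A, the same type of bond as in the chosen plan but in the other ring. The precursor is the diketo-dioxinone A4.
- **Forward key step:** a tertiary amine promotes aldol addition of the dioxinone α-carbon to the pentyl ketone, and dehydration gives A5.
- **In favour:** the conditions are milder than hydroxide. The carboxyl emerges masked and activated, so decarboxylation is not an issue. O-2 and O-4 are differentiated from the start (O-4 free, O-2 tied into the acetal), which saves the demethylation of the chosen ring A line. Opening A5 with a benzyl alkoxide would give 10, so one folding product could feed both rings. On protecting-group economy and convergence the alternative is the equal or the better of the chosen plan.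
- **Against:** the folding brings no chlorine. After O-methylation, A5 would need electrophilic chlorination at C8 and not C6 to reach A6, with no dependable bias. A4 needs several acylation steps, against two steps for 6. Opening A6 with the hindered, weakly nucleophilic phenoxide of 10 is less certain than opening with alkoxides.
- **Comparison:** the mechanism is the same aldol–dehydration logic. The chosen plan applies it to ring B, whose substitution is exactly that of the bare polyketide. The alternative applies it to ring A, which needs two further adjustments, one of them regiochemically unsecured. The step count is comparable only if A5 serves both rings; otherwise it is longer.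

**Alternative 3:** Ring A benzannulation on a ring B ynoate ester.
- **Cut:** the C1–C2 and C5–C6 bonds of ring A. The pieces are the chlorinated diene A7 and the aryl ynoate A8, which is the 4-O-oct-2-ynoyl ester of 10.
- **Forward key step:** cycloaddition of A7 to A8 and aromatisation by loss of the methoxy group give A9, which is the same compound as 18.
- **In favour:** chlorine, methoxyl and hydroxyl of ring A are all placed by construction. This is as secure as the metalation used in the chosen plan and better than any late chlorination. The free 2-hydroxyl appears without a protecting group. From 10 the estimate is about four steps to 18, against five through 16, so it is equal or marginally better on step count.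
- **Against:** A8 is made from 10, so ring B is still required and the chosen key step (or another source of ring B) remains necessary. A7 is tetrasubstituted at the chlorinated carbon, which disfavours the s-cis conformer and lowers reactivity. The aryl ester of A8 is an activated acyl group that a silyl ketene acetal can attack, or the sequence can stop at an open Michael adduct. The free phenol of ring B consumes silyl reagent.
- **Comparison:** this is complementary, not competing, because it disconnects ring A while the chosen plan disconnects ring B. A sensitive diene and a pericyclic step stand against lithiation, formylation and oxidation of a stable arene. The chosen ring A line is longer by about one step but rests on more predictable reactions.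

Key step: step 3

Assumption: 1,3-dimethoxy-5-pentylbenzene (11), the dimethyl ether of olivetol, is taken as a catalogue compound, so both ring A oxygens start as methyl ethers and are differentiated in step 7.

## Route

Step 1
Reactants: 1 2,6-dimethyl-4H-pyran-4-one; 2 1-iodobutane
Product: 4 2-methyl-6-pentyl-4H-pyran-4-one, via lateral lithio species 3 (not isolated)
Conditions: LiN(SiMe3)2 (1.0 equiv), THF, −78 °C; then 2 (1.3 equiv), −78 → −20 °C
Reagents that add atoms: none
Why: Lateral lithiation of a 2-methyl-4-pyranone gives a vinylogous enolate (3) that is C-alkylated at the exocyclic carbon by a primary iodide in an SN2 reaction. A silylamide base and low temperature limit addition to the ring and self-condensation, and using no excess base limits a second alkylation.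

Step 2
Reactants: 4 2-methyl-6-pentyl-4H-pyran-4-one
Product: 6 2-(4-oxo-6-pentyl-4H-pyran-2-yl)acetic acid, via lateral lithio species 5 (not isolated)
Conditions: LiN(SiMe3)2 (1.1 equiv), THF, −78 °C; cannulated into CO2-saturated THF, −78 °C; cold aq. HCl to pH 2, extraction into aq. NaHCO3 and re-acidification at 0 °C
Reagents that add atoms: carbon dioxide, O=C=O
Why: Kinetic lateral deprotonation favours the primary methyl over the more hindered pentyl methylene, and the anion 5 is carboxylated at carbon. Inverse addition into excess carbon dioxide prevents the more acidic product from quenching unreacted 5. Cold acid–base isolation without heating avoids decarboxylation of this vinylogous β-keto acid and returns unreacted 4.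

Step 3
Reactants: 6 2-(4-oxo-6-pentyl-4H-pyran-2-yl)acetic acid
Product: 9 olivetolic acid (2,4-dihydroxy-6-pentylbenzoic acid), via 3,5,7-trioxododecanoic acid 7 (not isolated), via cyclic aldol 8 (not isolated)
Conditions: 2 M aq. KOH (6 equiv), degassed, Ar, 0 °C → rt; then 2 M HCl to pH 2–3 at 0 °C
Reagents that add atoms: none
Why: Hydroxide first converts 6 into its carboxylate, then adds in vinylogous fashion to the pentyl-bearing ring carbon, and retro-oxa-Michael cleavage of the ring C–O bond releases the open chain 7 as its enolate salt; the water taken up here is given back on aromatisation, so the step is a net isomerisation. In 7 (chain numbered from the carboxyl) the C2 carbanion, stabilised by the carboxylate and the C3 carbonyl, attacks the C7 ketone to give the β-hydroxy ketone 8, which loses water by E1cB and tautomerises to 9; this makes the bond between C1 and C6 of ring B. The closest known reaction type is the hydroxide-induced opening of 4-pyranone-2-acetic acids (masked 3,5,7-triketo acids) with aldol recyclisation to orsellinic-type acids. Ring B closes in a 6-(enolendo)-exo-trig aldol mode, with the C2=C3 enolate inside the new ring and the C7 carbonyl oxygen outside it. No stereocentre remains, since the two sp3 centres of 8 form without control and are erased by dehydration and enolisation. The step needs site selectivity for C2-to-C7 closure over the C8-to-C3 closure that would give an arylacetic acid, and it must avoid Claisen closure and loss of carbon dioxide. C2 is activated by two acyl groups and C8 by one, which favours the wanted enolate by several pK units; the chain end is a carboxylate and cannot act as the acyl acceptor of a Claisen condensation; and the β-keto acid exists only as its salt until the arene has formed, with cold acidification protecting 9. Aromatisation makes the closure irreversible and draws the ring-opening equilibrium forward.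

Step 4
Reactants: 9 olivetolic acid
Product: 10 benzyl 2,4-dihydroxy-6-pentylbenzoate
Conditions: BnBr (1.05 equiv), KHCO3 (1.2 equiv), DMF, rt
Reagents that add atoms: benzyl bromide, BrCc1ccccc1
Why: Bicarbonate ionises only the carboxylic acid, so SN2 O-alkylation gives the benzyl ester and leaves both phenols free. Room temperature avoids decarboxylation of 9.

Step 5
Reactants: 11 1,3-dimethoxy-5-pentylbenzene
Product: 13 2-chloro-1,3-dimethoxy-5-pentylbenzene, via 2-lithio-1,3-dimethoxy-5-pentylbenzene 12 (not isolated)
Conditions: n-BuLi (1.1 equiv), THF, 0 °C → rt; then C2Cl6 (1.2 equiv), −78 °C → rt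
Reagents that add atoms: hexachloroethane, ClC(Cl)(Cl)C(Cl)(Cl)Cl
Why: Directed ortho-metalation takes place at the C–H flanked by both methoxy groups, which is the most acidic and best coordinated site, and the aryllithium 12 is chlorinated by halogen transfer from hexachloroethane. This fixes chlorine between the two oxygens, a position that electrophilic chlorination would not select.

Step 6
Reactants: 13 2-chloro-1,3-dimethoxy-5-pentylbenzene
Product: 14 3-chloro-2,4-dimethoxy-6-pentylbenzaldehyde
Conditions: Cl2CHOMe (1.5 equiv), TiCl4 (2.2 equiv), CH2Cl2, −78 → 0 °C; then ice/aq. HCl
Reagents that add atoms: dichloromethyl methyl ether, COC(Cl)Cl; water, O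
Why: Rieche formylation, in which the TiCl4-activated chloro(methoxy)carbenium ion attacks a position ortho to one methoxyl and para to the other, and the α-chloro ether is hydrolysed to the aldehyde on work-up. The two open positions of 13 are equivalent by symmetry, so only one regioisomer can form; any partial loss of the 2-O-methyl group converges in step 7.

Step 7
Reactants: 14 3-chloro-2,4-dimethoxy-6-pentylbenzaldehyde
Product: 15 3-chloro-2-hydroxy-4-methoxy-6-pentylbenzaldehyde
Conditions: BCl3 (1.2 equiv), CH2Cl2, −78 → 0 °C; then H2O
Reagents that add atoms: none
Why: Chelation-controlled ether cleavage, in which boron binds the aldehyde oxygen and the neighbouring methoxy oxygen in a six-membered chelate and chloride removes that methyl group. The 4-methoxy group cannot chelate and is kept.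

Step 8
Reactants: 15 3-chloro-2-hydroxy-4-methoxy-6-pentylbenzaldehyde
Product: 16 3-chloro-2-hydroxy-4-methoxy-6-pentylbenzoic acid
Conditions: NaClO2 (1.5 equiv), NaH2PO4, 2-methyl-2-butene (excess), t-BuOH/THF/H2O, 0 °C → rt
Reagents that add atoms: sodium chlorite, [Na+].[O-]Cl=O
Why: Pinnick oxidation, in which chlorous acid adds to the aldehyde and fragments to the acid and hypochlorous acid. The alkene scavenges the hypochlorous acid before it can chlorinate the open C5 position of the phenolic ring.

Step 9
Reactants: 16 3-chloro-2-hydroxy-4-methoxy-6-pentylbenzoic acid; 10 benzyl 2,4-dihydroxy-6-pentylbenzoate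
Product: 18 benzyl 4-[(3-chloro-2-hydroxy-4-methoxy-6-pentylbenzoyl)oxy]-2-hydroxy-6-pentylbenzoate, via mixed aroyl trifluoroacetyl anhydride 17 (not isolated)
Conditions: (CF3CO)2O (4 equiv), toluene, 0 °C → rt; then aq. NaHCO3
Reagents that add atoms: none
Why: Esterification through a mixed trifluoroacetic anhydride, in which 17 ionises towards an acylium ion stabilised by the ortho and para oxygens, so that even a di-ortho-substituted aroyl group is transferred to a phenol. O-4 of 10 is the only unchelated hydroxyl; the 2-hydroxyls of both partners are hydrogen-bonded to carbonyls and hindered, and any aryl trifluoroacetate formed is hydrolysed in the bicarbonate work-up.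

Step 10
Reactants: 18 benzyl 4-[(3-chloro-2-hydroxy-4-methoxy-6-pentylbenzoyl)oxy]-2-hydroxy-6-pentylbenzoate
Product: 19 4-[(3-chloro-2-hydroxy-4-methoxy-6-pentylbenzoyl)oxy]-2-hydroxy-6-pentylbenzoic acid (target)
Conditions: H2 (1 atm), Pd/C (10% Pd on carbon), EtOAc, rt, stopped at full conversion
Reagents that add atoms: none
Why: Catalytic hydrogenolysis of the benzylic C–O bond of the ester. A benzyl ester is cleaved much faster than an electron-rich, di-ortho-substituted aryl chloride in a neutral, base-free medium, and the aryl ester is inert to these conditions.

## Compound list

1 | 2,6-dimethyl-4H-pyran-4-one | Cc1cc(=O)cc(C)o1 | starting material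
2 | 1-iodobutane | CCCCI | starting material
3 | 2-(lithiomethyl)-6-methyl-4H-pyran-4-one | [Li]Cc1cc(=O)cc(C)o1 | intermediate (not isolated)
4 | 2-methyl-6-pentyl-4H-pyran-4-one | CCCCCc1cc(=O)cc(C)o1 | intermediate
5 | 2-(lithiomethyl)-6-pentyl-4H-pyran-4-one | [Li]Cc1cc(=O)cc(CCCCC)o1 | intermediate (not isolated)
6 | 2-(4-oxo-6-pentyl-4H-pyran-2-yl)acetic acid | CCCCCc1cc(=O)cc(CC(=O)O)o1 | intermediate
7 | 3,5,7-trioxododecanoic acid | CCCCCC(=O)CC(=O)CC(=O)CC(=O)O | intermediate (not isolated)
8 | 6-hydroxy-2,4-dioxo-6-pentylcyclohexane-1-carboxylic acid (two transient sp3 centres, uncontrolled, erased in the same step) | CCCCCC1(O)CC(=O)CC(=O)C1C(=O)O | intermediate (not isolated)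
9 | olivetolic acid (2,4-dihydroxy-6-pentylbenzoic acid) | CCCCCc1cc(O)cc(O)c1C(=O)O | intermediate
10 | benzyl 2,4-dihydroxy-6-pentylbenzoate | CCCCCc1cc(O)cc(O)c1C(=O)OCc1ccccc1 | intermediate
11 | 1,3-dimethoxy-5-pentylbenzene | CCCCCc1cc(OC)cc(OC)c1 | starting material
12 | 2-lithio-1,3-dimethoxy-5-pentylbenzene | [Li]c1c(OC)cc(CCCCC)cc1OC | intermediate (not isolated)
13 | 2-chloro-1,3-dimethoxy-5-pentylbenzene | CCCCCc1cc(OC)c(Cl)c(OC)c1 | intermediate
14 | 3-chloro-2,4-dimethoxy-6-pentylbenzaldehyde | CCCCCc1cc(OC)c(Cl)c(OC)c1C=O | intermediate
15 | 3-chloro-2-hydroxy-4-methoxy-6-pentylbenzaldehyde | CCCCCc1cc(OC)c(Cl)c(O)c1C=O | intermediate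
16 | 3-chloro-2-hydroxy-4-methoxy-6-pentylbenzoic acid | CCCCCc1cc(OC)c(Cl)c(O)c1C(=O)O | intermediate
17 | 3-chloro-2-hydroxy-4-methoxy-6-pentylbenzoic trifluoroacetic anhydride | CCCCCc1cc(OC)c(Cl)c(O)c1C(=O)OC(=O)C(F)(F)F | intermediate (not isolated)
18 | benzyl 4-[(3-chloro-2-hydroxy-4-methoxy-6-pentylbenzoyl)oxy]-2-hydroxy-6-pentylbenzoate | CCCCCc1cc(OC(=O)c2c(CCCCC)cc(OC)c(Cl)c2O)cc(O)c1C(=O)OCc1ccccc1 | intermediate
19 | 4-[(3-chloro-2-hydroxy-4-methoxy-6-pentylbenzoyl)oxy]-2-hydroxy-6-pentylbenzoic acid | CCCCCc1cc(OC(=O)c2c(CCCCC)cc(OC)c(Cl)c2O)cc(O)c1C(=O)O | target

## Step count and risk

Total step count: 10. Longest linear sequence: 6 steps (steps 1, 2, 3, 4, 9, 10; the ring A branch through steps 5, 6, 7, 8, 9, 10 is equally long).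

**Step 3 (key step).** The most likely failure is slow ring opening of a 2,6-dialkyl-4-pyranone that carries an anionic side chain. Forcing it with heat or stronger base invites loss of carbon dioxide at the β-keto acid stage, retro-Claisen scission of the polyketone, or closure in the wrong aldol sense. A chain that has not cyclised when acid is added simply recloses to a pyranone or lactonises. The fallback gives up building ring B and carboxylates a preformed resorcinol instead. It sets out from 11, which is demethylated with BBr3 in CH2Cl2 to olivetol F1 (also purchasable). F1 is then heated with MeOMgOCO2Me (methyl magnesium carbonate) in DMF at about 120 °C and acidified cold. This ortho-carboxylation through a magnesium chelate should place the carboxyl ortho to one hydroxyl and para to the other, and the 2,6-dihydroxy isomer would have to be separated if it forms. The fallback returns to the route at 9.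

**Step 2.** The risks are incomplete site control in the deprotonation (the pentyl methylene competing with the methyl), proton transfer from the product to unreacted anion, and decarboxylation during isolation. The fallback traps the anion as an ester that can be purified. From 4, deprotonation with LiN(SiMe3)2 (2.2 equiv) and acylation with di-tert-butyl dicarbonate should give tert-butyl 2-(4-oxo-6-pentyl-4H-pyran-2-yl)acetate F2. This is chromatographed free of any regioisomer and cleaved with CF3CO2H in CH2Cl2 at 0 °C, returning to the route at 6.

**Step 1.** The risks are proton exchange between product and anion followed by a second alkylation, self-condensation of the anion with neutral pyranone, and a slow SN2 reaction at low temperature. The fallback replaces alkylation by an aldol sequence. From 1, the same lithio species is added to butanal at −78 °C to give racemic 2-(2-hydroxypentyl)-6-methyl-4H-pyran-4-one F3. Acid-catalysed dehydration (catalytic TsOH, toluene, heat) gives (E)-2-methyl-6-(pent-1-en-1-yl)-4H-pyran-4-one F4. Hydrogenation of the side-chain alkene (H2, Pd/C, EtOAc) returns to the route at 4.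

**Step 9.** The risks are Friedel–Crafts C-acylation of the electron-rich ring of 10 under acylium conditions, self-acylation of 16 through its own hydroxyl, and unproductive trifluoroacetylation of O-4. The fallback masks the ring A hydroxyl and acylates under basic conditions. From 15, benzylation (BnBr, K2CO3, DMF) gives 2-(benzyloxy)-3-chloro-4-methoxy-6-pentylbenzaldehyde F5. Pinnick oxidation gives 2-(benzyloxy)-3-chloro-4-methoxy-6-pentylbenzoic acid F6. Oxalyl chloride with catalytic DMF gives 2-(benzyloxy)-3-chloro-4-methoxy-6-pentylbenzoyl chloride F7. Acylation of 10 (K2CO3, acetone) at the more acidic, unchelated O-4 gives benzyl 4-{[2-(benzyloxy)-3-chloro-4-methoxy-6-pentylbenzoyl]oxy}-2-hydroxy-6-pentylbenzoate F8. Hydrogenolysis of both benzyl groups (H2, Pd/C, EtOAc) returns to the route at 19.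

**Step 10.** The risk is competing hydrogenolysis of the aryl C–Cl bond alongside debenzylation, particularly if the reaction runs on after conversion is complete. The fallback changes the carboxyl protecting group to one removed without hydrogen. From 9, allyl bromide and KHCO3 in DMF give allyl 2,4-dihydroxy-6-pentylbenzoate F9. Coupling with 16 under the conditions of step 9 gives allyl 4-[(3-chloro-2-hydroxy-4-methoxy-6-pentylbenzoyl)oxy]-2-hydroxy-6-pentylbenzoate F10. Deallylation with catalytic Pd(PPh3)4 (a zerovalent palladium complex) and PhSiH3 in CH2Cl2 at room temperature returns to the route at 19.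

## Further compounds

F1 | step 3 | olivetol (5-pentylbenzene-1,3-diol) | CCCCCc1cc(O)cc(O)c1
F2 | step 2 | tert-butyl 2-(4-oxo-6-pentyl-4H-pyran-2-yl)acetate | CCCCCc1cc(=O)cc(CC(=O)OC(C)(C)C)o1
F3 | step 1 | 2-(2-hydroxypentyl)-6-methyl-4H-pyran-4-one (racemic) | CCCC(O)Cc1cc(=O)cc(C)o1
F4 | step 1 | (E)-2-methyl-6-(pent-1-en-1-yl)-4H-pyran-4-one | CCC/C=C/c1cc(=O)cc(C)o1
F5 | step 9 | 2-(benzyloxy)-3-chloro-4-methoxy-6-pentylbenzaldehyde | CCCCCc1cc(OC)c(Cl)c(OCc2ccccc2)c1C=O
F6 | step 9 | 2-(benzyloxy)-3-chloro-4-methoxy-6-pentylbenzoic acid | CCCCCc1cc(OC)c(Cl)c(OCc2ccccc2)c1C(=O)O
F7 | step 9 | 2-(benzyloxy)-3-chloro-4-methoxy-6-pentylbenzoyl chloride | CCCCCc1cc(OC)c(Cl)c(OCc2ccccc2)c1C(=O)Cl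
F8 | step 9 | benzyl 4-{[2-(benzyloxy)-3-chloro-4-methoxy-6-pentylbenzoyl]oxy}-2-hydroxy-6-pentylbenzoate | CCCCCc1cc(OC(=O)c2c(CCCCC)cc(OC)c(Cl)c2OCc2ccccc2)cc(O)c1C(=O)OCc1ccccc1
F9 | step 10 | allyl 2,4-dihydroxy-6-pentylbenzoate | CCCCCc1cc(O)cc(O)c1C(=O)OCC=C
F10 | step 10 | allyl 4-[(3-chloro-2-hydroxy-4-methoxy-6-pentylbenzoyl)oxy]-2-hydroxy-6-pentylbenzoate | CCCCCc1cc(OC(=O)c2c(CCCCC)cc(OC)c(Cl)c2O)cc(O)c1C(=O)OCC=C
A1 | alternative 1 | 4-methoxy-4-[(trimethylsilyl)oxy]buta-1,3-dien-2-yl 2-(benzyloxy)-3-chloro-4-methoxy-6-pentylbenzoate | C=C(OC(=O)c1c(CCCCC)cc(OC)c(Cl)c1OCc1ccccc1)C=C(OC)O[Si](C)(C)C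
A2 | alternative 1 | benzyl oct-2-ynoate | CCCCCC#CC(=O)OCc1ccccc1
A3 | alternative 1 | benzyl 4-{[2-(benzyloxy)-3-chloro-4-methoxy-6-pentylbenzoyl]oxy}-2-hydroxy-6-pentylbenzoate | CCCCCc1cc(OC(=O)c2c(CCCCC)cc(OC)c(Cl)c2OCc2ccccc2)cc(O)c1C(=O)OCc1ccccc1
A4 | alternative 2 | 2,2-dimethyl-6-(2,4-dioxononyl)-4H-1,3-dioxin-4-one | CCCCCC(=O)CC(=O)CC1=CC(=O)OC(C)(C)O1
A5 | alternative 2 | 7-hydroxy-2,2-dimethyl-5-pentyl-4H-1,3-benzodioxin-4-one | CCCCCc1cc(O)cc2c1C(=O)OC(C)(C)O2
A6 | alternative 2 | 8-chloro-7-methoxy-2,2-dimethyl-5-pentyl-4H-1,3-benzodioxin-4-one | CCCCCc1cc(OC)c(Cl)c2c1C(=O)OC(C)(C)O2
A7 | alternative 3 | [(2-chloro-1,3-dimethoxybuta-1,3-dien-1-yl)oxy]trimethylsilane | C=C(OC)C(Cl)=C(OC)O[Si](C)(C)C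
A8 | alternative 3 | benzyl 2-hydroxy-4-(oct-2-ynoyloxy)-6-pentylbenzoate | CCCCCC#CC(=O)Oc1cc(O)c(C(=O)OCc2ccccc2)c(CCCCC)c1
A9 | alternative 3 | benzyl 4-[(3-chloro-2-hydroxy-4-methoxy-6-pentylbenzoyl)oxy]-2-hydroxy-6-pentylbenzoate | CCCCCc1cc(OC(=O)c2c(CCCCC)cc(OC)c(Cl)c2O)cc(O)c1C(=O)OCc1ccccc1
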